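**Plan**

1. Retrosynthetic cuts: both phenol protecting groups come off last. Ring B (the oxolane whose ArCH carbon sits next to the C–OH bridgehead) is cut at its benzylic C–O bond and at its aryl–CH bond, back to a bicyclic bridgehead-hydroxy γ-lactone and an aryl Grignard reagent. The bridgehead OH is traced back to an acetyl group.
2. Ring A (the other oxolane) is cut at two bonds at once, CH2–C(bridgehead) and O–CH(aryl): its O–CH2 unit is formaldehyde and its three carbons are a lactone-fused donor–acceptor cyclopropane.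
3. Feature that allows this: in ring A the aryl-bearing carbon (a cation-stabilising donor site) and the bridgehead carbinol carbon stand 1,3 across the bridgehead CH. The carbinol carbon can carry two carbonyl acceptors: the lactone C=O (later the ArCH–O carbon of ring B) and an acetyl group (later the OH).
4. Forward order: Z-cinnamyl alcohol, diazoacetoacetate, asymmetric intramolecular cyclopropanation (lactone ring plus cyclopropane), (3+2) annulation with formaldehyde (ring A), Baeyer–Villiger oxidation (OH), lactol/Grignard addition/acid cycloetherification (ring B), deprotection.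
5. Stereochemistry: the absolute sense comes from the chiral dirhodium catalyst. The Z alkene gives the endo-aryl cyclopropane and inversion in the annulation turns that aryl group exo. The cis ring fusion fixes the quaternary carbon (retention in the Baeyer–Villiger step). The second aryl group goes exo in the cationic ring closure.

Key step: step 8

Remark: the dirhodium catalyst in step 7 is used as the antipode that gives the (1R,5S,6S) cyclopropane.

**Route**

Step 1
Reactants: 1 4-bromo-2-methoxyphenol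
Product: 2 4-bromo-2-methoxyphenyl 4-methylbenzenesulfonate
Conditions: TsCl, Et3N, DMAP (cat.), CH2Cl2, 0 °C to rt
Reagents that add atoms: 4-methylbenzenesulfonyl chloride (TsCl), Cc1ccc(cc1)S(Cl)(=O)=O
Why: O-sulfonylation of the phenol gives an aryl sulfonate that is stable to the later acid, peracid and hydride steps and that lowers the donor strength of this arene, which the key step needs.

Step 2
Reactants: 2 4-bromo-2-methoxyphenyl 4-methylbenzenesulfonate; 3 prop-2-yn-1-ol
Product: 4 4-(3-hydroxyprop-1-yn-1-yl)-2-methoxyphenyl 4-methylbenzenesulfonate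
Conditions: Pd(PPh3)2Cl2 (3 mol %), CuI (5 mol %), Et3N, 70 °C
Reagents that add atoms: none
Why: Sonogashira coupling, in which zerovalent palladium inserts into the C–Br bond much faster than into the aryl C–O sulfonate bond and the copper acetylide of 3 transmetallates.

Step 3
Reactants: 4 4-(3-hydroxyprop-1-yn-1-yl)-2-methoxyphenyl 4-methylbenzenesulfonate
Product: 5 4-[(1Z)-3-hydroxyprop-1-en-1-yl]-2-methoxyphenyl 4-methylbenzenesulfonate
Conditions: H2 (1 atm), Pd/CaCO3 poisoned with Pb(OAc)2, quinoline, EtOAc, rt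
Reagents that add atoms: none
Why: Lindlar semihydrogenation adds H2 syn on the poisoned palladium surface and should stop at the Z alkene, whose geometry later places the aryl group endo on the cyclopropane.

Step 4
Reactants: 5 4-[(1Z)-3-hydroxyprop-1-en-1-yl]-2-methoxyphenyl 4-methylbenzenesulfonate; 6 2,2,6-trimethyl-4H-1,3-dioxin-4-one
Product: 7 (2Z)-3-[3-methoxy-4-(tosyloxy)phenyl]prop-2-en-1-yl 3-oxobutanoate
Conditions: xylenes, 135 °C, acetone distilled off
Reagents that add atoms: none
Why: Thermal retro-[4+2] cleavage of the dioxinone gives acetylketene, which the allylic alcohol traps as the acetoacetate (acetoacetylation).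

Step 5
Reactants: 7 (2Z)-3-[3-methoxy-4-(tosyloxy)phenyl]prop-2-en-1-yl 3-oxobutanoate
Product: 8 (2Z)-3-[3-methoxy-4-(tosyloxy)phenyl]prop-2-en-1-yl 2-diazo-3-oxobutanoate
Conditions: 4-acetamidobenzenesulfonyl azide, Et3N, MeCN, 0 °C to rt
Reagents that add atoms: 4-acetamidobenzenesulfonyl azide, CC(=O)Nc1ccc(cc1)S(=O)(=O)N=[N+]=[N-]
Why: Regitz diazo transfer to the active methylene of the β-keto ester.

Step 6
Reactants: 8 (2Z)-3-[3-methoxy-4-(tosyloxy)phenyl]prop-2-en-1-yl 2-diazo-3-oxobutanoate
Product: 9 (2Z)-3-[3-methoxy-4-(tosyloxy)phenyl]prop-2-en-1-yl 3-[(tert-butyldimethylsilyl)oxy]-2-diazobut-3-enoate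
Conditions: TBSOTf, Et3N, CH2Cl2, 0 °C
Reagents that add atoms: tert-butyldimethylsilyl trifluoromethanesulfonate (TBSOTf), CC(C)(C)[Si](C)(C)OS(=O)(=O)C(F)(F)F
Why: Silyl enol ether formation turns the acceptor/acceptor diazo compound into a vinyl (donor/acceptor) diazo ester, the carbene class that chiral dirhodium carboxylates transfer with better selectivity.

Step 7
Reactants: 9 (2Z)-3-[3-methoxy-4-(tosyloxy)phenyl]prop-2-en-1-yl 3-[(tert-butyldimethylsilyl)oxy]-2-diazobut-3-enoate
Product: 11 (1R,5S,6S)-1-acetyl-6-[3-methoxy-4-(tosyloxy)phenyl]-3-oxabicyclo[3.1.0]hexan-2-one, via silyl enol ether cyclopropane 10 (not isolated)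
Conditions: Rh2(NTTL)4 (1 mol %, enantiomer giving the (1R,5S,6S) cyclopropane), toluene, 0 °C to rt; then 1 M HCl, THF, 0 °C
Reagents that add atoms: none
Why: Intramolecular cyclopropanation by the chiral dirhodium carbene is concerted, so the Z geometry is kept (aryl endo, cis to the lactone CH2) while the catalyst selects the alkene face and sets all three stereocentres; acid hydrolysis of the silyl enol ether then frees the acetyl group.

Step 8
Reactants: 11 (1R,5S,6S)-1-acetyl-6-[3-methoxy-4-(tosyloxy)phenyl]-3-oxabicyclo[3.1.0]hexan-2-one; 12 formaldehyde (anhydrous monomer, freshly cracked from paraformaldehyde, excess)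
Product: 13 (3aS,4R,6aS)-6a-acetyl-4-[3-methoxy-4-(tosyloxy)phenyl]tetrahydro-1H,3H-furo[3,4-c]furan-1-one
Conditions: Sn(OTf)2 (10 mol %), 4 Å molecular sieves, ClCH2CH2Cl, 0 °C to 40 °C
Reagents that add atoms: none
Why: Proposed new method: Sn(OTf)2 chelates the acetyl and lactone carbonyls of 11 and polarises the cyclopropane bond between the acceptor-bearing bridgehead carbon and the aryl-bearing carbon; the carbonyl oxygen of 12 opens this bond by backside attack at the benzylic carbon, and the tin enolate then closes onto the carbon of the O-alkylated formaldehyde oxocarbenium ion. The closest known reaction type is the Lewis-acid-catalysed (3+2) annulation of aldehydes with 2-arylcyclopropane-1,1-diesters to tetrahydrofurans; monomeric formaldehyde as the carbonyl partner and a lactone-fused 1-acyl cyclopropane as the three-carbon partner are not established, hence the label. The one ring closed is the oxolane of ring A, by a 5-(enolexo)-endo-trig aldol-type attack on the oxocarbenium ion, a mode that is usual for such cations. The benzylic stereocentre is set by inversion in the SN2-like opening, so the endo aryl group of 11 ends up exo, trans to the lactone CH2; the quaternary bridgehead centre is fixed by the cis ring fusion, the only fusion this bicyclo[3.3.0] frame allows. The step needs cleavage of the aryl-substituted cyclopropane bond only, which the aryl donor secures, and inversion instead of ionisation to a free benzylic cation, which the electron-poor sulfonate on the arene secures by holding the donor strength near that of a halophenyl group.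

Step 9
Reactants: 13 (3aS,4R,6aS)-6a-acetyl-4-[3-methoxy-4-(tosyloxy)phenyl]tetrahydro-1H,3H-furo[3,4-c]furan-1-one
Product: 15 (3aS,4R,6aR)-6a-hydroxy-4-[3-methoxy-4-(tosyloxy)phenyl]tetrahydro-1H,3H-furo[3,4-c]furan-1-one, via bridgehead acetate 14 (not isolated)
Conditions: mCPBA, CF3CO2H (cat.), CH2Cl2, rt; then K2CO3, MeOH, 0 °C
Reagents that add atoms: 3-chloroperoxybenzoic acid (mCPBA), OOC(=O)c1cccc(Cl)c1
Why: Baeyer–Villiger oxidation, in which the quaternary bridgehead carbon should migrate in preference to methyl with retention of configuration, turns the acetyl activating group into the tertiary acetate, and mild methanolysis then frees the bridgehead alcohol.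

Step 10
Reactants: 15 (3aS,4R,6aR)-6a-hydroxy-4-[3-methoxy-4-(tosyloxy)phenyl]tetrahydro-1H,3H-furo[3,4-c]furan-1-one
Product: 16 (3aS,4R,6aR)-4-[3-methoxy-4-(tosyloxy)phenyl]tetrahydro-1H,3H-furo[3,4-c]furan-1,6a-diol (both anomers)
Conditions: i-Bu2AlH (2.5 equiv), CH2Cl2, −78 °C; aq potassium sodium tartrate
Reagents that add atoms: none
Why: Half-reduction of the γ-lactone with i-Bu2AlH should stop at the lactol because the tetrahedral aluminate is stable at −78 °C; the aryl sulfonate is inert at this temperature.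

Step 11
Reactants: 1 4-bromo-2-methoxyphenol
Product: 17 (4-bromo-2-methoxyphenoxy)(tert-butyl)dimethylsilane
Conditions: TBSCl, imidazole, DMF, rt
Reagents that add atoms: tert-butyldimethylsilyl chloride (TBSCl), CC(C)(C)[Si](C)(C)Cl
Why: Imidazole-catalysed O-silylation masks the phenol for Grignard formation and leaves this arene electron-rich, as the cationic ring closure in step 13 requires.

Step 12
Reactants: 16 (3aS,4R,6aR)-4-[3-methoxy-4-(tosyloxy)phenyl]tetrahydro-1H,3H-furo[3,4-c]furan-1,6a-diol; 17 (4-bromo-2-methoxyphenoxy)(tert-butyl)dimethylsilane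
Product: 19 (3R,4S,5R)-3-{[4-(tert-butyldimethylsilyloxy)-3-methoxyphenyl](hydroxy)methyl}-4-(hydroxymethyl)-5-[3-methoxy-4-(tosyloxy)phenyl]oxolan-3-ol (both carbinol epimers), via arylmagnesium bromide 18 (not isolated)
Conditions: 17 (3.5 equiv), Mg, THF, 45 °C; then 16, THF, 0 °C; aq NH4Cl
Reagents that add atoms: none
Why: Grignard addition to the open hydroxy-aldehyde form of the lactol, after the excess reagent has deprotonated both hydroxyls; chelation by the neighbouring magnesium alkoxide should favour the carbinol configuration of the target, but this centre is formed again in step 13 and is left open here.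

Step 13
Reactants: 19 (3R,4S,5R)-3-{[4-(tert-butyldimethylsilyloxy)-3-methoxyphenyl](hydroxy)methyl}-4-(hydroxymethyl)-5-[3-methoxy-4-(tosyloxy)phenyl]oxolan-3-ol
Product: 20 (1R,3aR,4S,6aS)-4-[4-(tert-butyldimethylsilyloxy)-3-methoxyphenyl]-1-[3-methoxy-4-(tosyloxy)phenyl]tetrahydro-1H,3H-furo[3,4-c]furan-3a(4H)-ol
Conditions: 10-camphorsulfonic acid (5 mol %), CH2Cl2, 0 °C
Reagents that add atoms: none
Why: Acid-catalysed SN1 cycloetherification (5-exo closure of the primary hydroxyl onto the para-silyloxybenzylic cation) should place the aryl group exo on the convex face, cis to the bridgehead hydroxyl, while the benzylic ether of ring A, on the sulfonate-bearing arene, is too electron-poor to ionise.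

Step 14
Reactants: 20 (1R,3aR,4S,6aS)-4-[4-(tert-butyldimethylsilyloxy)-3-methoxyphenyl]-1-[3-methoxy-4-(tosyloxy)phenyl]tetrahydro-1H,3H-furo[3,4-c]furan-3a(4H)-ol
Product: 21 (1R,3aR,4S,6aS)-1,4-bis(4-hydroxy-3-methoxyphenyl)tetrahydro-1H,3H-furo[3,4-c]furan-3a(4H)-ol
Conditions: KOH, MeOH/THF/H2O, 50 °C, argon; then aq NH4Cl
Reagents that add atoms: none
Why: Hydroxide attacks the sulfur of the aryl sulfonate and the silicon of the aryl silyl ether, which frees both phenols without touching the ether rings or the tertiary alcohol.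

**Compound list**

1 | 4-bromo-2-methoxyphenol | COc1cc(Br)ccc1O | starting material
2 | 4-bromo-2-methoxyphenyl 4-methylbenzenesulfonate | COc1cc(Br)ccc1OS(=O)(=O)c1ccc(C)cc1 | intermediate
3 | prop-2-yn-1-ol | C#CCO | starting material
4 | 4-(3-hydroxyprop-1-yn-1-yl)-2-methoxyphenyl 4-methylbenzenesulfonate | COc1cc(C#CCO)ccc1OS(=O)(=O)c1ccc(C)cc1 | intermediate
5 | 4-[(1Z)-3-hydroxyprop-1-en-1-yl]-2-methoxyphenyl 4-methylbenzenesulfonate | COc1cc(/C=C\CO)ccc1OS(=O)(=O)c1ccc(C)cc1 | intermediate
6 | 2,2,6-trimethyl-4H-1,3-dioxin-4-one | CC1=CC(=O)OC(C)(C)O1 | starting material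
7 | (2Z)-3-[3-methoxy-4-(tosyloxy)phenyl]prop-2-en-1-yl 3-oxobutanoate | CC(=O)CC(=O)OC/C=C\c1ccc(OS(=O)(=O)c2ccc(C)cc2)c(OC)c1 | intermediate
8 | (2Z)-3-[3-methoxy-4-(tosyloxy)phenyl]prop-2-en-1-yl 2-diazo-3-oxobutanoate | CC(=O)C(=[N+]=[N-])C(=O)OC/C=C\c1ccc(OS(=O)(=O)c2ccc(C)cc2)c(OC)c1 | intermediate
9 | (2Z)-3-[3-methoxy-4-(tosyloxy)phenyl]prop-2-en-1-yl 3-[(tert-butyldimethylsilyl)oxy]-2-diazobut-3-enoate | C=C(O[Si](C)(C)C(C)(C)C)C(=[N+]=[N-])C(=O)OC/C=C\c1ccc(OS(=O)(=O)c2ccc(C)cc2)c(OC)c1 | intermediate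
10 | (1R,5S,6S)-1-{1-[(tert-butyldimethylsilyl)oxy]ethenyl}-6-[3-methoxy-4-(tosyloxy)phenyl]-3-oxabicyclo[3.1.0]hexan-2-one | C=C(O[Si](C)(C)C(C)(C)C)[C@]12C(=O)OC[C@H]1[C@H]2c1ccc(OS(=O)(=O)c2ccc(C)cc2)c(OC)c1 | intermediate
11 | (1R,5S,6S)-1-acetyl-6-[3-methoxy-4-(tosyloxy)phenyl]-3-oxabicyclo[3.1.0]hexan-2-one (aryl endo) | CC(=O)[C@]12C(=O)OC[C@H]1[C@H]2c1ccc(OS(=O)(=O)c2ccc(C)cc2)c(OC)c1 | intermediate
12 | formaldehyde | C=O | starting material
13 | (3aS,4R,6aS)-6a-acetyl-4-[3-methoxy-4-(tosyloxy)phenyl]tetrahydro-1H,3H-furo[3,4-c]furan-1-one | COc1cc([C@@H]2OC[C@@]3(C(C)=O)C(=O)OC[C@@H]23)ccc1OS(=O)(=O)c1ccc(C)cc1 | intermediate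
14 | (3aS,4R,6aR)-4-[3-methoxy-4-(tosyloxy)phenyl]-1-oxotetrahydro-1H,3H-furo[3,4-c]furan-6a-yl acetate | COc1cc([C@@H]2OC[C@@]3(OC(C)=O)C(=O)OC[C@@H]23)ccc1OS(=O)(=O)c1ccc(C)cc1 | intermediate
15 | (3aS,4R,6aR)-6a-hydroxy-4-[3-methoxy-4-(tosyloxy)phenyl]tetrahydro-1H,3H-furo[3,4-c]furan-1-one | COc1cc([C@@H]2OC[C@@]3(O)C(=O)OC[C@@H]23)ccc1OS(=O)(=O)c1ccc(C)cc1 | intermediate
16 | (3aS,4R,6aR)-4-[3-methoxy-4-(tosyloxy)phenyl]tetrahydro-1H,3H-furo[3,4-c]furan-1,6a-diol (both anomers) | COc1cc([C@@H]2OC[C@@]3(O)C(O)OC[C@@H]23)ccc1OS(=O)(=O)c1ccc(C)cc1 | intermediate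
17 | (4-bromo-2-methoxyphenoxy)(tert-butyl)dimethylsilane | COc1cc(Br)ccc1O[Si](C)(C)C(C)(C)C | intermediate
18 | [4-(tert-butyldimethylsilyloxy)-3-methoxyphenyl]magnesium bromide | COc1cc([Mg]Br)ccc1O[Si](C)(C)C(C)(C)C | intermediate
19 | (3R,4S,5R)-3-{[4-(tert-butyldimethylsilyloxy)-3-methoxyphenyl](hydroxy)methyl}-4-(hydroxymethyl)-5-[3-methoxy-4-(tosyloxy)phenyl]oxolan-3-ol (both carbinol epimers) | COc1cc([C@@H]2OC[C@@](O)(C(O)c3ccc(O[Si](C)(C)C(C)(C)C)c(OC)c3)[C@H]2CO)ccc1OS(=O)(=O)c1ccc(C)cc1 | intermediate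
20 | (1R,3aR,4S,6aS)-4-[4-(tert-butyldimethylsilyloxy)-3-methoxyphenyl]-1-[3-methoxy-4-(tosyloxy)phenyl]tetrahydro-1H,3H-furo[3,4-c]furan-3a(4H)-ol | COc1cc([C@@H]2OC[C@@]3(O)[C@H](c4ccc(O[Si](C)(C)C(C)(C)C)c(OC)c4)OC[C@@H]23)ccc1OS(=O)(=O)c1ccc(C)cc1 | intermediate
21 | (1R,3aR,4S,6aS)-1,4-bis(4-hydroxy-3-methoxyphenyl)tetrahydro-1H,3H-furo[3,4-c]furan-3a(4H)-ol (both aryl groups exo, bridgehead OH and H cis) | COc1cc([C@@H]2OC[C@@]3(O)[C@H](c4ccc(O)c(OC)c4)OC[C@@H]23)ccc1O | target

**Step count and risks**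

Total steps: 14. Longest linear sequence: 13 (steps 1 to 10, then 12 to 14; step 11 is the side branch).

Steps most likely to fail:

1. Step 8 (Proposed new method). Formaldehyde may oligomerise faster than its weakly basic oxygen attacks the tempered cyclopropane, or the cyclopropane may open by ionisation so that the inversion at the benzylic carbon is lost. The fallback uses known chemistry and sets out from 11. Sc(OTf)3-catalysed hydrative ring opening (water, 1,4-dioxane; SN2-like, inversion at the benzylic carbon) should give the benzylic alcohol (4S)-3-acetyl-4-{(R)-hydroxy[3-methoxy-4-(tosyloxy)phenyl]methyl}oxolan-2-one F1. Chloromethylation of its hydroxyl with paraformaldehyde and HCl gas (CH2Cl2, 0 °C) should give the chloromethyl ether (4S)-3-acetyl-4-{(R)-(chloromethoxy)[3-methoxy-4-(tosyloxy)phenyl]methyl}oxolan-2-one F2. i-Pr2NEt then closes the oxolane by intramolecular C-alkylation of the 2-acyl lactone (5-exo-tet, cis fusion enforced by the tether), and the route is rejoined at 13.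

2. Step 9. The Baeyer–Villiger oxidation may be slow because the migrating quaternary carbon is electron-poor, or methyl may migrate in its place. The fallback sets out from 13. Retro-Claisen deacetylation (NaOMe cat., MeOH, 0 °C) should give the cis-fused lactone (3aS,4R,6aS)-4-[3-methoxy-4-(tosyloxy)phenyl]tetrahydro-1H,3H-furo[3,4-c]furan-1-one F3. Hydroxylation of its potassium enolate (KN(SiMe3)2, THF, −78 °C; 2-(phenylsulfonyl)-3-phenyloxaziridine) brings the oxygen in on the only face the cis fusion allows, and the route is rejoined at 15.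

3. Step 13. The closure onto the planar benzylic cation may show poor facial selectivity, or the cation may undergo a 1,2-shift (semipinacol ring expansion) next to the tertiary carbinol. The fallback sets out from lactol 16 and bypasses 19. Exchange of the anomeric hydroxyl with benzenesulfinic acid and CaCl2 (CH2Cl2, rt) should give the sulfone (3aS,4R,6aR)-4-[3-methoxy-4-(tosyloxy)phenyl]-1-(phenylsulfonyl)tetrahydro-1H,3H-furo[3,4-c]furan-6a(6H)-ol F4. The arylzinc reagent [4-(tert-butyldimethylsilyloxy)-3-methoxyphenyl]zinc bromide F5, made from 18 and ZnBr2, then replaces the sulfinate through the ring oxocarbenium ion (THF, rt). The aryl group should enter from the convex face, cis to the bridgehead alkoxide, and the route is rejoined at 20.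

**Further compounds**

F1 | step 8 | (4S)-3-acetyl-4-{(R)-hydroxy[3-methoxy-4-(tosyloxy)phenyl]methyl}oxolan-2-one | CC(=O)C1C(=O)OC[C@H]1[C@@H](O)c1ccc(OS(=O)(=O)c2ccc(C)cc2)c(OC)c1
F2 | step 8 | (4S)-3-acetyl-4-{(R)-(chloromethoxy)[3-methoxy-4-(tosyloxy)phenyl]methyl}oxolan-2-one | CC(=O)C1C(=O)OC[C@H]1[C@@H](OCCl)c1ccc(OS(=O)(=O)c2ccc(C)cc2)c(OC)c1
F3 | step 9 | (3aS,4R,6aS)-4-[3-methoxy-4-(tosyloxy)phenyl]tetrahydro-1H,3H-furo[3,4-c]furan-1-one | COc1cc([C@@H]2OC[C@H]3C(=O)OC[C@@H]23)ccc1OS(=O)(=O)c1ccc(C)cc1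
F4 | step 13 | (3aS,4R,6aR)-4-[3-methoxy-4-(tosyloxy)phenyl]-1-(phenylsulfonyl)tetrahydro-1H,3H-furo[3,4-c]furan-6a(6H)-ol | COc1cc([C@@H]2OC[C@@]3(O)C(S(=O)(=O)c4ccccc4)OC[C@@H]23)ccc1OS(=O)(=O)c1ccc(C)cc1
F5 | step 13 | [4-(tert-butyldimethylsilyloxy)-3-methoxyphenyl]zinc bromide | COc1cc([Zn]Br)ccc1O[Si](C)(C)C(C)(C)C
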